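**Retrosynthetic overview**
1. Target 27 ⇐ tetra-O-benzyl ether 26 by hydrogenolysis (ring A: C1 butanoyl, C2 OH, C3 Me, C4 OH, C5 CH2, C6 OH; ring B: C1' CH2, C2' OH, C3' Me, C4' OMe, C5' butanoyl, C6' OH).
2. 26 ⇐ ring A aryne 25 (C1≡C6) + butanoic acid 24. The route rests on the butanoyl carbon C1 and the hydroxyl carbon C6 of ring A being adjacent, with the C2 oxygen beside C1 to steer the addition; the C6–O and C1–C(=O) bonds form together.
3. Aryne precursor 23 ⇐ Negishi union at the C5–CH2 bond of ring A bromo silyl triflate 12 with ring B benzylzinc chloride 22, which already carries the C5' ketone.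
4. 12 ⇐ 3,5-bis(benzyloxy)-4-methylphenol 7 (dibromination, retro-Brook shift, triflation) ⇐ benzoate 1. 22 ⇐ 2-methylphloroglucinol 13 (formylation, para O-methylation, benzylation, bromination, reduction, acylation, chlorination).
5. No ring is formed: both benzene rings are bought and only re-substituted; the target has no stereocenter.

Key step: step 15

Remark: 2-methylbenzene-1,3,5-triol (13) and N-methoxy-N-methylbutanamide are taken to be catalogue chemicals.

**Step 1**
Reactants: 1 methyl 3,5-dihydroxy-4-methylbenzoate; 2 benzyl bromide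
Product: 3 methyl 3,5-bis(benzyloxy)-4-methylbenzoate
Conditions: BnBr (2.3 equiv in all), K2CO3, DMF, 60 °C
Reagents that add atoms: benzyl bromide (second equivalent), BrCc1ccccc1
Why: Williamson etherification of both phenols, each taking one benzyl group from one molecule of benzyl bromide, is routine with carbonate base and leaves the methyl ester untouched.

**Step 2**
Reactants: 3 methyl 3,5-bis(benzyloxy)-4-methylbenzoate
Product: 4 3,5-bis(benzyloxy)-N-methoxy-N,4-dimethylbenzamide
Conditions: MeNHOMe·HCl, i-PrMgCl, THF, −20 → 0 °C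
Reagents that add atoms: N,O-dimethylhydroxylamine hydrochloride, CNOC.Cl
Why: The chloromagnesium amide made from the hydroxylamine salt and i-PrMgCl displaces methoxide from the ester (ester aminolysis to a Weinreb amide), and the benzyl ethers are inert to the Grignard base.

**Step 3**
Reactants: 4 3,5-bis(benzyloxy)-N-methoxy-N,4-dimethylbenzamide
Product: 5 1-[3,5-bis(benzyloxy)-4-methylphenyl]ethan-1-one
Conditions: MeMgCl, THF, 0 °C; aq NH4Cl
Reagents that add atoms: methylmagnesium chloride, C[Mg]Cl
Why: Weinreb ketone synthesis, in which the chelated tetrahedral adduct holds until work-up so that a single methyl group is delivered.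

**Step 4**
Reactants: 5 1-[3,5-bis(benzyloxy)-4-methylphenyl]ethan-1-one
Product: 7 3,5-bis(benzyloxy)-4-methylphenol, via aryl acetate 6 (not isolated)
Conditions: mCPBA, TFA (1 equiv), CH2Cl2, 0 °C → rt; then K2CO3, MeOH, rt
Reagents that add atoms: meta-chloroperoxybenzoic acid, OOC(=O)c1cccc(Cl)c1
Why: Baeyer–Villiger oxidation, in which aryl migrates in preference to methyl, should give the aryl acetate, which carbonate-catalysed methanolysis cleaves to the phenol; the methyl ketone is used because this ring has no ortho or para donor to support a direct aldehyde-to-formate oxidation.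

**Step 5**
Reactants: 7 3,5-bis(benzyloxy)-4-methylphenol
Product: 8 3,5-bis(benzyloxy)-2,6-dibromo-4-methylphenol
Conditions: NBS (2.05 equiv), CH2Cl2, −20 → 0 °C
Reagents that add atoms: N-bromosuccinimide, O=C1CCC(=O)N1Br
Why: Electrophilic aromatic bromination at the two equivalent positions ortho to the free hydroxyl, which are the only unsubstituted ring carbons and are activated by three oxygen substituents.

**Step 6**
Reactants: 8 3,5-bis(benzyloxy)-2,6-dibromo-4-methylphenol
Product: 12 3,5-bis(benzyloxy)-2-bromo-4-methyl-6-(trimethylsilyl)phenyl trifluoromethanesulfonate, via aryl silyl ether 9 (not isolated), via aryllithium 10 (not isolated), via lithium silylphenoxide 11 (not isolated)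
Conditions: HMDS, THF, 65 °C, evaporate; n-BuLi (1.05 equiv), THF, −100 → −78 °C; Tf2O, −100 °C → rt
Reagents that add atoms: hexamethyldisilazane, C[Si](C)(C)N[Si](C)(C)C; trifluoromethanesulfonic anhydride, O=S(=O)(OS(=O)(=O)C(F)(F)F)C(F)(F)F
Why: O-silylation, bromine–lithium exchange of one of the two equivalent bromines, anionic 1,3-silyl shift from oxygen to carbon (retro-Brook rearrangement) and O-triflation of the phenoxide make up the standard one-flask route from ortho-bromophenols to 2-(trimethylsilyl)aryl triflates, and the symmetry of 8 removes any site question.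

**Step 7**
Reactants: 13 2-methylbenzene-1,3,5-triol (2-methylphloroglucinol)
Product: 14 2,4,6-trihydroxy-3-methylbenzaldehyde
Conditions: POCl3, DMF, EtOAc, 0 °C → rt; then H2O, 50 °C
Reagents that add atoms: N,N-dimethylformamide, CN(C)C=O; water, O
Why: Vilsmeier–Haack formylation at one of the two equivalent free positions of the phloroglucinol ring, the first formyl group deactivating the ring against a second.

**Step 8**
Reactants: 14 2,4,6-trihydroxy-3-methylbenzaldehyde
Product: 15 2,6-dihydroxy-4-methoxy-3-methylbenzaldehyde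
Conditions: Me2SO4 (1.05 equiv), K2CO3 (1.0 equiv), acetone, 0 °C → rt
Reagents that add atoms: dimethyl sulfate, COS(=O)(=O)OC
Why: Williamson O-methylation limited to one equivalent, in which the 4-hydroxyl para to the aldehyde is the most acidic and the only one that cannot hydrogen-bond to the carbonyl oxygen, so it should react first.

**Step 9**
Reactants: 15 2,6-dihydroxy-4-methoxy-3-methylbenzaldehyde; 2 benzyl bromide
Product: 16 2,6-bis(benzyloxy)-4-methoxy-3-methylbenzaldehyde
Conditions: BnBr (2.5 equiv in all), K2CO3, DMF, 70 °C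
Reagents that add atoms: benzyl bromide (second equivalent), BrCc1ccccc1
Why: Williamson benzylation under forcing conditions alkylates both remaining hydrogen-bonded hydroxyls, each with one molecule of benzyl bromide.

**Step 10**
Reactants: 16 2,6-bis(benzyloxy)-4-methoxy-3-methylbenzaldehyde
Product: 17 2,6-bis(benzyloxy)-3-bromo-4-methoxy-5-methylbenzaldehyde
Conditions: NBS (1.05 equiv), MeCN, 0 °C → rt
Reagents that add atoms: N-bromosuccinimide, O=C1CCC(=O)N1Br
Why: Electrophilic aromatic bromination at the single free ring position, which lies ortho or para to all three alkoxy groups.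

**Step 11**
Reactants: 17 2,6-bis(benzyloxy)-3-bromo-4-methoxy-5-methylbenzaldehyde
Product: 18 [2,6-bis(benzyloxy)-3-bromo-4-methoxy-5-methylphenyl]methanol
Conditions: NaBH4, THF/MeOH, 0 °C
Reagents that add atoms: none
Why: Borohydride reduction of the aldehyde to the benzylic alcohol, with the aryl bromide and the ethers untouched.

**Step 12**
Reactants: 18 [2,6-bis(benzyloxy)-3-bromo-4-methoxy-5-methylphenyl]methanol
Product: 20 1-[4,6-bis(benzyloxy)-5-(hydroxymethyl)-2-methoxy-3-methylphenyl]butan-1-one, via dilithio species 19 (not isolated)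
Conditions: n-BuLi (2.1 equiv), THF, −78 °C; N-methoxy-N-methylbutanamide, −78 → 0 °C; aq NH4Cl
Reagents that add atoms: N-methoxy-N-methylbutanamide, CCCC(=O)N(C)OC
Why: Deprotonation of the hydroxyl and bromine–lithium exchange give a dilithio species whose aryllithium is acylated once by the Weinreb amide (Weinreb ketone synthesis), the alkoxide serving as protection in the flask.

**Step 13**
Reactants: 20 1-[4,6-bis(benzyloxy)-5-(hydroxymethyl)-2-methoxy-3-methylphenyl]butan-1-one
Product: 21 1-[4,6-bis(benzyloxy)-5-(chloromethyl)-2-methoxy-3-methylphenyl]butan-1-one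
Conditions: SOCl2 (1.2 equiv), CH2Cl2, 0 °C; used crude
Reagents that add atoms: thionyl chloride, O=S(Cl)Cl
Why: Deoxychlorination of an electron-rich benzylic alcohol through its chlorosulfite is fast at 0 °C, and the hexasubstituted ring offers no site for self-alkylation.

**Step 14**
Reactants: 21 1-[4,6-bis(benzyloxy)-5-(chloromethyl)-2-methoxy-3-methylphenyl]butan-1-one; 12 3,5-bis(benzyloxy)-2-bromo-4-methyl-6-(trimethylsilyl)phenyl trifluoromethanesulfonate
Product: 23 3,5-bis(benzyloxy)-2-{[2,6-bis(benzyloxy)-3-butanoyl-4-methoxy-5-methylphenyl]methyl}-4-methyl-6-(trimethylsilyl)phenyl trifluoromethanesulfonate, via benzylzinc chloride 22 (not isolated)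
Conditions: Zn dust, LiCl, THF, 25 °C; then 12, Pd(P(t-Bu)3)2 (5 mol%), THF/NMP, 25 → 50 °C
Reagents that add atoms: none
Why: LiCl-assisted zinc insertion into the benzylic chloride gives a ketone-tolerant benzylzinc reagent, and Negishi cross-coupling under a bulky monophosphine zerovalent palladium catalyst should insert into the C–Br bond in preference to the C–OTf bond, which is the poorer partner for this catalyst type and is shielded by the neighbouring trimethylsilyl group.

**Step 15**
Reactants: 23 3,5-bis(benzyloxy)-2-{[2,6-bis(benzyloxy)-3-butanoyl-4-methoxy-5-methylphenyl]methyl}-4-methyl-6-(trimethylsilyl)phenyl trifluoromethanesulfonate; 24 butanoic acid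
Product: 26 1-[2,4-bis(benzyloxy)-5-{[2,6-bis(benzyloxy)-3-butanoyl-4-methoxy-5-methylphenyl]methyl}-6-hydroxy-3-methylphenyl]butan-1-one, via aryne 25 (not isolated)
Conditions: CsF (4 equiv), butanoic acid (1.2 equiv), THF, 125 °C, sealed tube
Reagents that add atoms: none
Why: Fluoride attacks silicon and triflate leaves, giving the ring A aryne 25 across C1 and C6; caesium butanoate adds through oxygen at C6, the aryl anion left at C1 attacks the neighbouring ester carbonyl (a transient four-membered adduct formed in a 4-exo-trig sense), and opening of that adduct to the phenoxide moves the acyl group from oxygen to carbon. The closest known reaction type is the fluoride-triggered insertion of arynes from 2-(trimethylsilyl)aryl triflates into the C–O bond of carboxylic acids to give ortho-hydroxyaryl ketones, run in hot THF where the acyl shift outruns protonation of the aryl anion. No ring of the product is closed and no stereocenter is formed. The step needs regioselectivity (oxygen at C6, acyl at C1): the inductively withdrawing benzyloxy group on C2 distorts the aryne so that C6 is the more electrophilic terminus and the developing charge at C1 sits beside oxygen, which should outweigh the steric bias of the bridge CH2 on C5. It also needs the acyl shift to beat proton capture, which is served by keeping the acid near one equivalent, excluding water and heating. The medium is not acidic, so the benzyl ethers, the ring B ketone and the diarylmethane bridge should pass unchanged.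

**Step 16**
Reactants: 26 1-[2,4-bis(benzyloxy)-5-{[2,6-bis(benzyloxy)-3-butanoyl-4-methoxy-5-methylphenyl]methyl}-6-hydroxy-3-methylphenyl]butan-1-one
Product: 27 1-[3-({3-butanoyl-2,6-dihydroxy-4-methoxy-5-methylphenyl}methyl)-2,4,6-trihydroxy-5-methylphenyl]butan-1-one
Conditions: H2 (1 atm), 10% Pd/C, EtOAc, rt
Reagents that add atoms: none
Why: Catalytic hydrogenolysis of the four aryl benzyl ethers under neutral conditions, which the hydrogen-bonded aryl ketones, the aryl methyl ether and the acid-sensitive methylene bridge should survive.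

**Compound list**
1 | methyl 3,5-dihydroxy-4-methylbenzoate | COC(=O)c1cc(O)c(C)c(O)c1 | starting material
2 | benzyl bromide | BrCc1ccccc1 | starting material
3 | methyl 3,5-bis(benzyloxy)-4-methylbenzoate | COC(=O)c1cc(OCc2ccccc2)c(C)c(OCc2ccccc2)c1 | intermediate
4 | 3,5-bis(benzyloxy)-N-methoxy-N,4-dimethylbenzamide | CON(C)C(=O)c1cc(OCc2ccccc2)c(C)c(OCc2ccccc2)c1 | intermediate
5 | 1-[3,5-bis(benzyloxy)-4-methylphenyl]ethan-1-one | CC(=O)c1cc(OCc2ccccc2)c(C)c(OCc2ccccc2)c1 | intermediate
6 | 3,5-bis(benzyloxy)-4-methylphenyl acetate | CC(=O)Oc1cc(OCc2ccccc2)c(C)c(OCc2ccccc2)c1 | intermediate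
7 | 3,5-bis(benzyloxy)-4-methylphenol | Oc1cc(OCc2ccccc2)c(C)c(OCc2ccccc2)c1 | intermediate
8 | 3,5-bis(benzyloxy)-2,6-dibromo-4-methylphenol | Oc1c(Br)c(OCc2ccccc2)c(C)c(OCc2ccccc2)c1Br | intermediate
9 | [3,5-bis(benzyloxy)-2,6-dibromo-4-methylphenoxy]trimethylsilane | C[Si](C)(C)Oc1c(Br)c(OCc2ccccc2)c(C)c(OCc2ccccc2)c1Br | intermediate
10 | {4,6-bis(benzyloxy)-3-bromo-5-methyl-2-[(trimethylsilyl)oxy]phenyl}lithium | [Li]c1c(O[Si](C)(C)C)c(Br)c(OCc2ccccc2)c(C)c1OCc1ccccc1 | intermediate
11 | lithium 3,5-bis(benzyloxy)-2-bromo-4-methyl-6-(trimethylsilyl)phenolate | [Li+].[O-]c1c(Br)c(OCc2ccccc2)c(C)c(OCc2ccccc2)c1[Si](C)(C)C | intermediate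
12 | 3,5-bis(benzyloxy)-2-bromo-4-methyl-6-(trimethylsilyl)phenyl trifluoromethanesulfonate | O=S(=O)(Oc1c(Br)c(OCc2ccccc2)c(C)c(OCc2ccccc2)c1[Si](C)(C)C)C(F)(F)F | intermediate
13 | 2-methylbenzene-1,3,5-triol (2-methylphloroglucinol) | Cc1c(O)cc(O)cc1O | starting material
14 | 2,4,6-trihydroxy-3-methylbenzaldehyde | O=Cc1c(O)cc(O)c(C)c1O | intermediate
15 | 2,6-dihydroxy-4-methoxy-3-methylbenzaldehyde | O=Cc1c(O)cc(OC)c(C)c1O | intermediate
16 | 2,6-bis(benzyloxy)-4-methoxy-3-methylbenzaldehyde | O=Cc1c(OCc2ccccc2)cc(OC)c(C)c1OCc1ccccc1 | intermediate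
17 | 2,6-bis(benzyloxy)-3-bromo-4-methoxy-5-methylbenzaldehyde | O=Cc1c(OCc2ccccc2)c(Br)c(OC)c(C)c1OCc1ccccc1 | intermediate
18 | [2,6-bis(benzyloxy)-3-bromo-4-methoxy-5-methylphenyl]methanol | OCc1c(OCc2ccccc2)c(Br)c(OC)c(C)c1OCc1ccccc1 | intermediate
19 | lithium [2,6-bis(benzyloxy)-3-lithio-4-methoxy-5-methylphenyl]methanolate | [Li]OCc1c(OCc2ccccc2)c([Li])c(OC)c(C)c1OCc1ccccc1 | intermediate
20 | 1-[4,6-bis(benzyloxy)-5-(hydroxymethyl)-2-methoxy-3-methylphenyl]butan-1-one | CCCC(=O)c1c(OC)c(C)c(OCc2ccccc2)c(CO)c1OCc1ccccc1 | intermediate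
21 | 1-[4,6-bis(benzyloxy)-5-(chloromethyl)-2-methoxy-3-methylphenyl]butan-1-one | CCCC(=O)c1c(OC)c(C)c(OCc2ccccc2)c(CCl)c1OCc1ccccc1 | intermediate
22 | {[2,6-bis(benzyloxy)-3-butanoyl-4-methoxy-5-methylphenyl]methyl}zinc chloride | CCCC(=O)c1c(OC)c(C)c(OCc2ccccc2)c(C[Zn]Cl)c1OCc1ccccc1 | intermediate
23 | 3,5-bis(benzyloxy)-2-{[2,6-bis(benzyloxy)-3-butanoyl-4-methoxy-5-methylphenyl]methyl}-4-methyl-6-(trimethylsilyl)phenyl trifluoromethanesulfonate | CCCC(=O)c1c(OC)c(C)c(OCc2ccccc2)c(Cc2c(OCc3ccccc3)c(C)c(OCc3ccccc3)c([Si](C)(C)C)c2OS(=O)(=O)C(F)(F)F)c1OCc1ccccc1 | intermediate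
24 | butanoic acid | CCCC(=O)O | starting material
25 | 1-[4,6-bis(benzyloxy)-5-{[2,4-bis(benzyloxy)-3-methylcyclohexa-1,3-dien-5-yn-1-yl]methyl}-2-methoxy-3-methylphenyl]butan-1-one (ring A aryne, triple bond C1–C6) | CCCC(=O)c1c(OC)c(C)c(OCc2ccccc2)c(CC2=C(OCc3ccccc3)C(C)=C(OCc3ccccc3)C#C2)c1OCc1ccccc1 | intermediate
26 | 1-[2,4-bis(benzyloxy)-5-{[2,6-bis(benzyloxy)-3-butanoyl-4-methoxy-5-methylphenyl]methyl}-6-hydroxy-3-methylphenyl]butan-1-one | CCCC(=O)c1c(OC)c(C)c(OCc2ccccc2)c(Cc2c(OCc3ccccc3)c(C)c(OCc3ccccc3)c(C(=O)CCC)c2O)c1OCc1ccccc1 | intermediate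
27 | 1-[3-({3-butanoyl-2,6-dihydroxy-4-methoxy-5-methylphenyl}methyl)-2,4,6-trihydroxy-5-methylphenyl]butan-1-one | CCCC(=O)c1c(O)c(C)c(O)c(Cc2c(O)c(C)c(OC)c(C(=O)CCC)c2O)c1O | target

**Step count**
Total: 16 steps. Longest linear sequence: 10 steps (steps 7 to 16); the ring A branch is steps 1 to 6.

**Steps most likely to fail**

Step 15. The aryl anion may be protonated before the acyl shift, the carboxylate may add at the wrong aryne carbon, or a benzyl ether oxygen of ring B beside the bridge may capture the aryne intramolecularly. The fallback makes the ring A ketone by organolithium acylation and does not use an aryne. It sets out from 8 and comes back at 27. Phenol 8 is benzylated (BnBr, K2CO3, DMF) to 1,3,5-tris(benzyloxy)-2,4-dibromo-6-methylbenzene F1. One bromine is exchanged (n-BuLi, THF, −78 °C) and the aryllithium is acylated with N-methoxy-N-methylbutanamide to give 1-[2,4,6-tris(benzyloxy)-3-bromo-5-methylphenyl]butan-1-one F2. Negishi coupling of F2 with zinc reagent 22 under the conditions of step 14 should give 1-[2,4,6-tris(benzyloxy)-3-{[2,6-bis(benzyloxy)-3-butanoyl-4-methoxy-5-methylphenyl]methyl}-5-methylphenyl]butan-1-one F3. Hydrogenolysis (H2, Pd/C, EtOAc) of F3 gives 27.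

Step 14. Oxidative addition at the doubly flanked C–Br bond may be slow, insertion into the C–OTf bond may compete, and the benzylic zinc reagent may homocouple. The fallback joins the rings by carbonyl addition before the silyl triflate is built. It sets out from 8 and 17 and comes back at 23. Phenol 8 is protected (MOMCl, i-Pr2NEt, CH2Cl2) as 1,3-bis(benzyloxy)-4,6-dibromo-5-(methoxymethoxy)-2-methylbenzene F4. Mono bromine–lithium exchange (n-BuLi, THF, −78 °C) and addition to aldehyde 17 give racemic [2,4-bis(benzyloxy)-5-bromo-6-(methoxymethoxy)-3-methylphenyl][2,6-bis(benzyloxy)-3-bromo-4-methoxy-5-methylphenyl]methanol F5. Ionic hydrogenation (Et3SiH, TFA, CH2Cl2, 0 °C) removes the carbinol hydroxyl and the methoxymethyl group to give 3,5-bis(benzyloxy)-2-{[2,6-bis(benzyloxy)-3-bromo-4-methoxy-5-methylphenyl]methyl}-6-bromo-4-methylphenol F6. O-Silylation (HMDS) and then n-BuLi (2.1 equiv, −78 °C) exchange both bromines; ring A undergoes the retro-Brook shift and the ring B aryllithium is acylated with N-methoxy-N-methylbutanamide. Aqueous quench gives 1-[4,6-bis(benzyloxy)-5-{[2,4-bis(benzyloxy)-6-hydroxy-3-methyl-5-(trimethylsilyl)phenyl]methyl}-2-methoxy-3-methylphenyl]butan-1-one F7. Triflation of F7 (Tf2O, pyridine, CH2Cl2, 0 °C) gives 23.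

Step 8. Site selectivity among the three hydroxyls may be lost through over-methylation or C-methylation of the phloroglucinol ring. The fallback methylates exhaustively and then removes the two ethers next to the aldehyde. It sets out from 14 and comes back at 15. Aldehyde 14 is permethylated (Me2SO4 excess, K2CO3, acetone, reflux) to 2,4,6-trimethoxy-3-methylbenzaldehyde F8. Chelation-directed cleavage of the two methyl ethers ortho to the aldehyde (AlCl3, CH2Cl2, 0 °C → rt) gives 15.

**Further compounds**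
F1 | step 15 | 1,3,5-tris(benzyloxy)-2,4-dibromo-6-methylbenzene | Cc1c(OCc2ccccc2)c(Br)c(OCc2ccccc2)c(Br)c1OCc1ccccc1
F2 | step 15 | 1-[2,4,6-tris(benzyloxy)-3-bromo-5-methylphenyl]butan-1-one | CCCC(=O)c1c(OCc2ccccc2)c(C)c(OCc2ccccc2)c(Br)c1OCc1ccccc1
F3 | step 15 | 1-[2,4,6-tris(benzyloxy)-3-{[2,6-bis(benzyloxy)-3-butanoyl-4-methoxy-5-methylphenyl]methyl}-5-methylphenyl]butan-1-one | CCCC(=O)c1c(OC)c(C)c(OCc2ccccc2)c(Cc2c(OCc3ccccc3)c(C)c(OCc3ccccc3)c(C(=O)CCC)c2OCc2ccccc2)c1OCc1ccccc1
F4 | step 14 | 1,3-bis(benzyloxy)-4,6-dibromo-5-(methoxymethoxy)-2-methylbenzene | COCOc1c(Br)c(OCc2ccccc2)c(C)c(OCc2ccccc2)c1Br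
F5 | step 14 | [2,4-bis(benzyloxy)-5-bromo-6-(methoxymethoxy)-3-methylphenyl][2,6-bis(benzyloxy)-3-bromo-4-methoxy-5-methylphenyl]methanol (racemic) | COCOc1c(Br)c(OCc2ccccc2)c(C)c(OCc2ccccc2)c1C(O)c1c(OCc2ccccc2)c(C)c(OC)c(Br)c1OCc1ccccc1
F6 | step 14 | 3,5-bis(benzyloxy)-2-{[2,6-bis(benzyloxy)-3-bromo-4-methoxy-5-methylphenyl]methyl}-6-bromo-4-methylphenol | Oc1c(Br)c(OCc2ccccc2)c(C)c(OCc2ccccc2)c1Cc1c(OCc2ccccc2)c(C)c(OC)c(Br)c1OCc1ccccc1
F7 | step 14 | 1-[4,6-bis(benzyloxy)-5-{[2,4-bis(benzyloxy)-6-hydroxy-3-methyl-5-(trimethylsilyl)phenyl]methyl}-2-methoxy-3-methylphenyl]butan-1-one | CCCC(=O)c1c(OC)c(C)c(OCc2ccccc2)c(Cc2c(OCc3ccccc3)c(C)c(OCc3ccccc3)c([Si](C)(C)C)c2O)c1OCc1ccccc1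
F8 | step 8 | 2,4,6-trimethoxy-3-methylbenzaldehyde | O=Cc1c(OC)cc(OC)c(C)c1OC
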